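26% of the Q charged is the highest D read in the birch run, and the oak run reads 26% at the same time, with 1.5 equiv of Z against 0.98 equiv. Our flask has less Z than either, so that height has to be carried down to it.

all flasks: Q 0.59 M
- birch: Z 0.98 equiv; run made earlier
- oak: Z 1.5 equiv; run made earlier
- flask: Z 0.700 equiv; time 10 h

- birch (time / h: D / %, Q / %): 0.167: 9, 77; 0.333: 16, 60; 0.500: 26, 46; 1.00: 22, 27; 2.00: 15, 10; 3.00: 8, 5; 6.00: 6, 2
- oak (time / h: D / %, Q / %): 0.167: 11, 75; 0.333: 22, 61; 0.500: 26, 49; 1.00: 24, 22; 2.00: 14, 7; 3.00: 11, 0; 6.00: 11, 1

(scatter of a reading: 1.5 percentage points)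

* time, not beyond 10 h, at which the flask holds most D
* the amount of D, in percent of the Q charged, at that time

- what was read earlier has a scatter of 1.5 percentage points, one standard deviation

We build the flask up in steps. With the main step alone, Q and Z giving D one for one, Z is the limiting reagent and its charge allows 70.0% of D. Now add the loss of D: in both runs D falls after its peak, to 6% in birch and 11% in oak at 6.00 h, so a peak is a balance of making and losing. Last comes the amount of Z. At that late time Q reads 2% and 1%, yet D differs, so Z counts.

We solve both ends and join them. At the high end, the highest readings of birch and oak stand level, but with a scatter of 1.5 percentage points on each they can hide a gain from the extra Z, so we read no ceiling from them. At the low end, we take the height to go with the Z charged, on a straight line from zero. Birch gives 26.5% of the Q charged for each equivalent of Z; we call this the peak per equivalent, the highest D divided by the Z charged. Our reckoning for the flask is 18.6%, near the runs' peak time, between 0.500 h and 1.00 h.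

The forecast differs in height: 25% at 0.65 h, holding that “Peak height and timing barely differ between the two runs”.

The flask gives 19.4% at 0.675 h.

    Q ⇌ G (K = 2.60, k = 4.30 × 10⁻⁴ s⁻¹)
    2 E → J (k = 0.00290 L mol⁻¹ s⁻¹)
    D ⇌ X (K = 10.0, k = 6.80 × 10⁻⁴ s⁻¹)
    G + E → D (k = 0.0260 L mol⁻¹ s⁻¹)
    Z → E (k = 4.20 × 10⁻⁴ s⁻¹)

That is 27.7% per equivalent against our 26.5%, with 36.0% of the flask's own Z charge still there at 0.675 h, and 5.6 points under the forecast. The same reckoning goes to a neighbouring flask, the same flask with 0.420 equiv of Z: the peak per equivalent gives 11.1%, and that neighbour reaches 12.4%, which is 29.5% per equivalent.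

The numbers in the tables come from a simulation on assumed constants; noise was put on by code.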